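**Retrosynthetic overview**

- C13–C14 is cut last: an alkenyl triflate on the intact decalin (from the side-chain methyl ketone) is joined to an α-silyloxy aldehyde that already carries the butenolide, in an electroreductive, zinc-chelation-controlled alkenylation that also sets C14.
- The aldehyde comes from a vinylogous Mukaiyama aldol of 2-silyloxy-4-methylfuran with (R)-glyceraldehyde acetonide (sets C15 and C16), then glycol cleavage that removes the glyceraldehyde stereocentre.
- The decalin comes from (+)-larixol: permanganate trims the side chain to the methyl ketone, a cobalt-mediated silylperoxidation puts in the 8α-oxygen, and a photochemical 1,5-hydrogen transfer from the 6α-nitrite oxygenates C18 (setting C4).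
- Ring order: rings A and B are bought fused in larixol; the butenolide ring is bought as 4-methylfuran-2(5H)-one and made stereogenic in the aldol; no ring is built.

Assumption: (+)-larixol (from larch oleoresin) is taken as a commercial starting material.
Numbering: labdane numbering for the decalin (C17 = 8β-CH3, C18 = 4α-CH2, C19 = 4β-CH3, C20 = 10β-CH3); side chain C11, C12, C13 (bearing the exocyclic CH2, C16), C14, C15; C16′ = butenolide γ-carbon.

**Step 1**
Reactants: 1 (+)-larixol (labda-8(17),14-diene-6α,13S-diol)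
Product: 2 6α-hydroxy-14,15-dinorlabd-8(17)-en-13-one
Conditions: KMnO4, MgSO4, acetone–H2O, 0 °C to rt
Reagents that add atoms: none
Why: Permanganate dihydroxylates the unhindered vinyl group and cleaves the resulting glycol/ketol (oxidative cleavage) down to the methyl ketone, while the hindered exocyclic 8(17)-alkene survives, as in the classical degradation of manool-type labdanes; only C13, which is not needed, is destroyed.

**Step 2**
Reactants: 2 6α-hydroxy-14,15-dinorlabd-8(17)-en-13-one
Product: 3 6α-hydroxy-8α-(triethylsilylperoxy)-14,15-dinorlabdan-13-one (8β-methyl)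
Conditions: Co(thd)2 (cobalt bis(2,2,6,6-tetramethylheptane-3,5-dionate), 5 mol %), Et3SiH, O2 (1 atm), 1,2-dichloroethane, rt
Reagents that add atoms: dioxygen O=O; triethylsilane CC[SiH](CC)CC
Why: Isayama–Mukaiyama hydrogen-atom-transfer silylperoxidation puts H on C17 and traps the tertiary C8 radical with O2 on the α-face, away from the axial C10 methyl, giving the 8α-O/8β-CH3 centre and leaving the tertiary oxygen masked so that 6-OH is the only free hydroxyl.

**Step 3**
Reactants: 3 6α-hydroxy-8α-(triethylsilylperoxy)-14,15-dinorlabdan-13-one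
Product: 5 6α-hydroxy-18-nitrooxy-8α-(triethylsilylperoxy)-14,15-dinorlabdan-13-one, via 6α-nitrite ester 4 (not isolated)
Conditions: NOCl, pyridine, −20 °C; then hν (365 nm), O2, MeCN, 10 °C
Reagents that add atoms: nitrosyl chloride O=NCl; dioxygen O=O
Why: Barton nitrite photolysis under oxygen: the equatorial 6α-alkoxy radical sits syn-pentane to the equatorial 4α-methyl, so 1,5-hydrogen transfer picks C18 over the axial C19 and the remote C20, and the C18 radical is trapped by O2/NO as the nitrate ester, which fixes C4 under control of C5 and C6.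

**Step 4**
Reactants: 5 6α-hydroxy-18-nitrooxy-8α-(triethylsilylperoxy)-14,15-dinorlabdan-13-one
Product: 6 6α,8α,18-trihydroxy-14,15-dinorlabdan-13-one
Conditions: Zn dust, AcOH–THF, 0 °C to rt
Reagents that add atoms: none
Why: Dissolving-metal reduction with zinc in acetic acid cleaves both the nitrate ester and the O–O bond of the silyl peroxide, unveiling the 18- and 8α-hydroxyls without touching the ketone or any stereocentre.

**Step 5**
Reactants: 6 6α,8α,18-trihydroxy-14,15-dinorlabdan-13-one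
Product: 7 6α,8α,18-tris(triethylsilyloxy)-14,15-dinorlabdan-13-one
Conditions: Et3SiOTf, 2,6-lutidine, CH2Cl2, −78 to 0 °C
Reagents that add atoms: triethylsilyl trifluoromethanesulfonate CC[Si](CC)(CC)OS(=O)(=O)C(F)(F)F
Why: Silyl ether formation with the silyl triflate protects the primary, secondary and hindered tertiary hydroxyls for the enolate and organometallic steps that follow.

**Step 6**
Reactants: 7 6α,8α,18-tris(triethylsilyloxy)-14,15-dinorlabdan-13-one
Product: 9 6α,8α,18-tris(triethylsilyloxy)-14,15-dinorlabd-13(16)-en-13-yl trifluoromethanesulfonate, via lithium enolate 8 (not isolated)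
Conditions: LiN(i-Pr)2, THF, −78 °C; then PhNTf2, −78 to 0 °C
Reagents that add atoms: N-phenylbis(trifluoromethanesulfonimide) O=S(=O)(N(c1ccccc1)S(=O)(=O)C(F)(F)F)C(F)(F)F
Why: Kinetic deprotonation of the methyl ketone on the methyl side and O-triflation of the less substituted enolate (kinetic enol triflate formation) gives the 1,1-disubstituted alkenyl triflate.

**Step 7**
Reactants: 10 4-methylfuran-2(5H)-one
Product: 11 tert-butyl(dimethyl)[(4-methylfuran-2-yl)oxy]silane
Conditions: t-BuMe2SiOTf, Et3N, CH2Cl2, 0 °C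
Reagents that add atoms: tert-butyldimethylsilyl trifluoromethanesulfonate CC(C)(C)[Si](C)(C)OS(=O)(=O)C(F)(F)F
Why: Soft enolisation and O-silylation of the butenolide gives the aromatic 2-silyloxyfuran (silyl dienol ether formation).

**Step 8**
Reactants: 11 tert-butyl(dimethyl)[(4-methylfuran-2-yl)oxy]silane; 12 (R)-2,3-O-isopropylideneglyceraldehyde
Product: 13 (5R)-5-{(S)-hydroxy[(4R)-2,2-dimethyl-1,3-dioxolan-4-yl]methyl}-4-methylfuran-2(5H)-one
Conditions: BF3·OEt2 (1.1 equiv), CH2Cl2, −78 °C; aq. NaHCO3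
Reagents that add atoms: none
Why: Vinylogous Mukaiyama aldol: the furan attacks through its γ-carbon on the BF3-activated aldehyde under Felkin–Anh control by the glyceraldehyde centre, giving the 4,5-threo-5,6-erythro adduct and so setting C16′ (R) and the carbinol C15.

**Step 9**
Reactants: 13 (5R)-5-{(S)-hydroxy[(4R)-2,2-dimethyl-1,3-dioxolan-4-yl]methyl}-4-methylfuran-2(5H)-one
Product: 14 (5R)-5-{(S)-(tert-butyldimethylsilyloxy)[(4R)-2,2-dimethyl-1,3-dioxolan-4-yl]methyl}-4-methylfuran-2(5H)-one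
Conditions: t-BuMe2SiOTf, 2,6-lutidine, CH2Cl2, −40 °C
Reagents that add atoms: tert-butyldimethylsilyl trifluoromethanesulfonate CC(C)(C)[Si](C)(C)OS(=O)(=O)C(F)(F)F
Why: Silyl ether formation under weakly basic conditions protects the carbinol without epimerising or eliminating at the acidic butenolide γ-position.

**Step 10**
Reactants: 14 (5R)-5-{(S)-(tert-butyldimethylsilyloxy)[(4R)-2,2-dimethyl-1,3-dioxolan-4-yl]methyl}-4-methylfuran-2(5H)-one
Product: 15 (2S)-2-(tert-butyldimethylsilyloxy)-2-[(2R)-3-methyl-5-oxo-2,5-dihydrofuran-2-yl]acetaldehyde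
Conditions: H5IO6, EtOAc, rt; used crude
Reagents that add atoms: none
Why: Periodic acid hydrolyses the terminal acetonide and cleaves the freed 1,2-diol in one pot (glycol cleavage), deleting the glyceraldehyde centre after it has done its work and leaving the α-silyloxy aldehyde.

**Step 11**
Reactants: 9 6α,8α,18-tris(triethylsilyloxy)-14,15-dinorlabd-13(16)-en-13-yl trifluoromethanesulfonate; 15 (2S)-2-(tert-butyldimethylsilyloxy)-2-[(2R)-3-methyl-5-oxo-2,5-dihydrofuran-2-yl]acetaldehyde
Product: 17 6,8,18-tris-O-triethylsilyl-15-O-tert-butyldimethylsilyl derivative of the target (14S,15R,16′R), via alkenylzinc triflate 16 (not isolated)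
Conditions: NiBr2·glyme (10 mol %), 2,2′-bipyridine (10 mol %), n-Bu4NPF6, THF–toluene (1:2), undivided cell, sacrificial Zn anode, nickel-foam cathode, 5 mA, 2.5 F/mol, 0 °C, 9 (1.3 equiv) and 15 both present; aq. NH4Cl
Reagents that add atoms: none
Why: Proposed new method: chelation-controlled electroreductive alkenylation, in which cathodically formed zerovalent nickel inserts into the C–OTf bond of 9, the alkenyl group passes to divalent zinc released from the anode (alkenylzinc triflate 16), and the same zinc cations chelate the aldehyde oxygen and the α-silyloxy oxygen of 15 in the weakly coordinating medium so that the alkenyl group adds to the Cram-chelate face away from the butenolide, giving the 14,15-syn (14S) carbinol; the closest known reaction types are the nickel-catalysed electrochemical zincation of aryl halides, the nickel/chromium electrochemical Nozaki–Hiyama–Kishi coupling and thermal chelation-controlled additions of vinylzinc reagents to α-silyloxy aldehydes.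

**Step 12**
Reactants: 17 6,8,18-tris-O-triethylsilyl-15-O-tert-butyldimethylsilyl derivative of the target
Product: 18 CNP0301623.1 (target)
Conditions: HF·pyridine, pyridine–THF, 0 °C to rt
Reagents that add atoms: none
Why: Fluoride-mediated global desilylation under buffered, non-basic conditions removes all four silyl ethers without epimerising the butenolide γ-centre or dehydrating the tertiary alcohol.

**Compound list**

1 | (+)-larixol, labda-8(17),14-diene-6α,13S-diol | C=C[C@@](C)(O)CC[C@@H]1[C@@]2(C)CCCC(C)(C)[C@@H]2[C@@H](O)CC1=C | starting material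
2 | 6α-hydroxy-14,15-dinorlabd-8(17)-en-13-one | CC(=O)CC[C@@H]1[C@@]2(C)CCCC(C)(C)[C@@H]2[C@@H](O)CC1=C | intermediate
3 | 6α-hydroxy-8α-(triethylsilylperoxy)-14,15-dinorlabdan-13-one | CC(=O)CC[C@@H]1[C@@]2(C)CCCC(C)(C)[C@@H]2[C@@H](O)C[C@@]1(C)OO[Si](CC)(CC)CC | intermediate
4 | 6α-nitrite ester of 3 | CC(=O)CC[C@@H]1[C@@]2(C)CCCC(C)(C)[C@@H]2[C@@H](ON=O)C[C@@]1(C)OO[Si](CC)(CC)CC | intermediate
5 | 6α-hydroxy-18-nitrooxy-8α-(triethylsilylperoxy)-14,15-dinorlabdan-13-one | CC(=O)CC[C@@H]1[C@@]2(C)CCC[C@@](C)(CO[N+](=O)[O-])[C@@H]2[C@@H](O)C[C@@]1(C)OO[Si](CC)(CC)CC | intermediate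
6 | 6α,8α,18-trihydroxy-14,15-dinorlabdan-13-one | CC(=O)CC[C@@H]1[C@@]2(C)CCC[C@@](C)(CO)[C@@H]2[C@@H](O)C[C@@]1(C)O | intermediate
7 | 6α,8α,18-tris(triethylsilyloxy)-14,15-dinorlabdan-13-one | CC(=O)CC[C@@H]1[C@@]2(C)CCC[C@@](C)(CO[Si](CC)(CC)CC)[C@@H]2[C@@H](O[Si](CC)(CC)CC)C[C@@]1(C)O[Si](CC)(CC)CC | intermediate
8 | lithium enolate of 7 (terminal, C13=C16) | [Li]OC(=C)CC[C@@H]1[C@@]2(C)CCC[C@@](C)(CO[Si](CC)(CC)CC)[C@@H]2[C@@H](O[Si](CC)(CC)CC)C[C@@]1(C)O[Si](CC)(CC)CC | intermediate
9 | 6α,8α,18-tris(triethylsilyloxy)-14,15-dinorlabd-13(16)-en-13-yl trifluoromethanesulfonate | C=C(OS(=O)(=O)C(F)(F)F)CC[C@@H]1[C@@]2(C)CCC[C@@](C)(CO[Si](CC)(CC)CC)[C@@H]2[C@@H](O[Si](CC)(CC)CC)C[C@@]1(C)O[Si](CC)(CC)CC | intermediate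
10 | 4-methylfuran-2(5H)-one | CC1=CC(=O)OC1 | starting material
11 | tert-butyl(dimethyl)[(4-methylfuran-2-yl)oxy]silane | Cc1cc(O[Si](C)(C)C(C)(C)C)oc1 | intermediate
12 | (R)-2,3-O-isopropylideneglyceraldehyde | O=C[C@H]1COC(C)(C)O1 | starting material
13 | (5R)-5-{(S)-hydroxy[(4R)-2,2-dimethyl-1,3-dioxolan-4-yl]methyl}-4-methylfuran-2(5H)-one | CC1(C)OC[C@@H](O1)[C@@H](O)[C@@H]1OC(=O)C=C1C | intermediate
14 | (5R)-5-{(S)-(tert-butyldimethylsilyloxy)[(4R)-2,2-dimethyl-1,3-dioxolan-4-yl]methyl}-4-methylfuran-2(5H)-one | CC1(C)OC[C@@H](O1)[C@@H](O[Si](C)(C)C(C)(C)C)[C@@H]1OC(=O)C=C1C | intermediate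
15 | (2S)-2-(tert-butyldimethylsilyloxy)-2-[(2R)-3-methyl-5-oxo-2,5-dihydrofuran-2-yl]acetaldehyde | O=C[C@@H](O[Si](C)(C)C(C)(C)C)[C@@H]1OC(=O)C=C1C | intermediate
16 | alkenylzinc triflate from 9 (zinc on C13) | C=C([Zn]OS(=O)(=O)C(F)(F)F)CC[C@@H]1[C@@]2(C)CCC[C@@](C)(CO[Si](CC)(CC)CC)[C@@H]2[C@@H](O[Si](CC)(CC)CC)C[C@@]1(C)O[Si](CC)(CC)CC | intermediate
17 | 6,8,18-tris-O-triethylsilyl-15-O-tert-butyldimethylsilyl derivative of the target (14S,15R,16′R) | C=C(CC[C@@H]1[C@@]2(C)CCC[C@@](C)(CO[Si](CC)(CC)CC)[C@@H]2[C@@H](O[Si](CC)(CC)CC)C[C@@]1(C)O[Si](CC)(CC)CC)[C@H](O)[C@@H](O[Si](C)(C)C(C)(C)C)[C@@H]1OC(=O)C=C1C | intermediate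
18 | CNP0301623.1 | C=C(CC[C@@H]1[C@@]2(C)CCC[C@@](C)(CO)[C@@H]2[C@@H](O)C[C@@]1(C)O)[C@H](O)[C@@H](O)[C@@H]1OC(=O)C=C1C | target

**Step count**

Total: 12 steps. Longest linear sequence: 8 steps (steps 1–6, 11, 12); the aldehyde branch is 4 steps (steps 7–10).

**Steps most likely to fail**

Step 11 (the proposed alkenylation). The alkenylzinc may add too slowly, the aldehyde may be reduced at the cathode, or chelation may lose to Felkin–Anh addition and give the C14 epimer. The fallback sets out from 9 and 15 and comes back at 17. The established chromium/nickel electrochemical Nozaki–Hiyama–Kishi coupling (CrCl2 20 mol %, NiCl2·glyme 2 mol %, Cp2ZrCl2, Al anode, DMF) joins 9 and 15 to the allylic alcohol without reliable control at C14, giving 17 together with its (14R)-epimer F1. Dess–Martin oxidation of the mixture converges both on the α′-silyloxy enone F2. Non-chelating 1,2-reduction (NaBH4, CeCl3·7H2O, MeOH, −78 °C), with hydride anti to the C15–O bond (Felkin–Anh), then gives the 14,15-syn alcohol 17, at the cost of two extra steps.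

Step 3 (nitrite photolysis under oxygen). The nitrate yield may be modest, and β-scission of the 6-alkoxy radical or α-nitrosation of the ketone may compete. The fallback sets out from the nitrite 4 and comes back at 6; it ends the radical chain with C–N instead of C–O bond formation. Photolysis of 4 under argon (classical Barton reaction), followed by warming in 2-propanol, gives the 18-oxime F3. Nitrosative deoximation (NaNO2, aqueous AcOH) gives the 18-aldehyde F4, which sits in equilibrium with its 6,18-lactol. NaBH(OAc)3 reduces this aldehyde in the presence of the methyl ketone to the 6α,18-diol silyl peroxide F5, and Zn/AcOH then cleaves the peroxide to give 6.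

Step 2 (silylperoxidation at C8). The facial selectivity of the radical trapping may be modest and the silyl peroxide may be awkward to handle. The fallback sets out from 1 and comes back at 6, replacing the radical oxygenation by two-electron chemistry. m-CPBA epoxidises the more nucleophilic 8(17)-alkene of larixol from the α-face to the 8α,17-epoxide F6. LiAlH4 opens it at the primary carbon to labd-14-ene-6α,8α,13-triol F7, and KMnO4 trims the side chain to 6α,8α-dihydroxy-14,15-dinorlabdan-13-one F8. With the tertiary hydroxyl free, NOCl (1.05 equiv, −30 °C) nitrosates the secondary 6-OH selectively to the 6α-nitrite F9. Photolysis under O2 gives the 18-nitrate F10, and Zn/AcOH reduction gives 6.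

**Further compounds**

F1 | step 11 | (14R)-epimer of 17 | C=C(CC[C@@H]1[C@@]2(C)CCC[C@@](C)(CO[Si](CC)(CC)CC)[C@@H]2[C@@H](O[Si](CC)(CC)CC)C[C@@]1(C)O[Si](CC)(CC)CC)[C@@H](O)[C@@H](O[Si](C)(C)C(C)(C)C)[C@@H]1OC(=O)C=C1C
F2 | step 11 | C14 ketone (α′-silyloxy enone) corresponding to 17 | C=C(CC[C@@H]1[C@@]2(C)CCC[C@@](C)(CO[Si](CC)(CC)CC)[C@@H]2[C@@H](O[Si](CC)(CC)CC)C[C@@]1(C)O[Si](CC)(CC)CC)C(=O)[C@@H](O[Si](C)(C)C(C)(C)C)[C@@H]1OC(=O)C=C1C
F3 | step 3 | 18-oxime of 6α-hydroxy-8α-(triethylsilylperoxy)-14,15-dinorlabdan-13-one | CC(=O)CC[C@@H]1[C@@]2(C)CCC[C@@](C)(C=NO)[C@@H]2[C@@H](O)C[C@@]1(C)OO[Si](CC)(CC)CC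
F4 | step 3 | 6α-hydroxy-13-oxo-8α-(triethylsilylperoxy)-14,15-dinorlabdan-18-al (open form of the 6,18-lactol) | CC(=O)CC[C@@H]1[C@@]2(C)CCC[C@@](C)(C=O)[C@@H]2[C@@H](O)C[C@@]1(C)OO[Si](CC)(CC)CC
F5 | step 3 | 6α,18-dihydroxy-8α-(triethylsilylperoxy)-14,15-dinorlabdan-13-one | CC(=O)CC[C@@H]1[C@@]2(C)CCC[C@@](C)(CO)[C@@H]2[C@@H](O)C[C@@]1(C)OO[Si](CC)(CC)CC
F6 | step 2 | 8α,17-epoxylabd-14-ene-6α,13S-diol | C=C[C@@](C)(O)CC[C@@H]1[C@@]2(C)CCCC(C)(C)[C@@H]2[C@@H](O)C[C@]13CO3
F7 | step 2 | labd-14-ene-6α,8α,13S-triol | C=C[C@@](C)(O)CC[C@@H]1[C@@]2(C)CCCC(C)(C)[C@@H]2[C@@H](O)C[C@@]1(C)O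
F8 | step 2 | 6α,8α-dihydroxy-14,15-dinorlabdan-13-one | CC(=O)CC[C@@H]1[C@@]2(C)CCCC(C)(C)[C@@H]2[C@@H](O)C[C@@]1(C)O
F9 | step 2 | 6α-nitrite ester of F8 | CC(=O)CC[C@@H]1[C@@]2(C)CCCC(C)(C)[C@@H]2[C@@H](ON=O)C[C@@]1(C)O
F10 | step 2 | 6α,8α-dihydroxy-18-nitrooxy-14,15-dinorlabdan-13-one | CC(=O)CC[C@@H]1[C@@]2(C)CCC[C@@](C)(CO[N+](=O)[O-])[C@@H]2[C@@H](O)C[C@@]1(C)O
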